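The route is built on cutting the C4–C19 bond of the 19,10-lactone. In the target, C19 is an ester carbonyl held between the quaternary carbon C4 and the α-oxygen on C10, spanning the lower face of ring A, and C4 is the direct neighbour of C3, which can be carried as a ketone. An enolate across C3–C4 can thus pick up C19 from a carbonate already attached to the C10 oxygen. This single operation makes C4–C19, closes the γ-lactone and sets the quaternary centre C4. The precursor is the tetracyclic ring A enone (C1=C2–C3=O, C4–H carrying C18) with a phenyl carbonate on the tertiary C10 oxygen, silyl ethers at C12, C13 and C15, and a fluoride-labile C7 ester.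

Key step: step 27

Remark on the chemistry: gibberellin numbering is used for every carbon from the alkylated dione on (C8 is the quaternary carbon, C15–C17 the propargyl carbons, ring B the five-membered ring, ring C the six-membered ring); β is the face of the C8 propargyl group and later of the C15–C16 bridge; the carbonate is made as the phenyl carbonate so that the non-enolisable β-keto lactone is released beside a poorly nucleophilic phenoxide; C7 is carried as a 2-(trimethylsilyl)ethyl ester; C15 is oxygenated before ring A is closed because selenium dioxide is expected to hydroxylate the exo (α) face, so the 15β-alcohol is reached through the 15-ketone.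

Step 1
Reactants: 1 cyclopentane-1,3-dione; 2 3-bromoprop-1-yne
Product: 3 2-(prop-2-yn-1-yl)cyclopentane-1,3-dione
Conditions: NaOH, H2O, 0 → 60 °C
Reagents that add atoms: none
Why: C-alkylation of the 1,3-dione enolate, which in water should be favoured over O-alkylation.

Step 2
Reactants: 3 2-(prop-2-yn-1-yl)cyclopentane-1,3-dione; 4 but-3-en-2-one
Product: 5 2-(3-oxobutyl)-2-(prop-2-yn-1-yl)cyclopentane-1,3-dione
Conditions: AcOH (cat.), H2O, 75 °C
Reagents that add atoms: none
Why: Michael addition of the acidic 2-substituted dione to the enone creates the C8 quaternary carbon (still prochiral).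

Step 3
Reactants: 5 2-(3-oxobutyl)-2-(prop-2-yn-1-yl)cyclopentane-1,3-dione
Product: 7 (R)-7a-(prop-2-yn-1-yl)-2,3,7,7a-tetrahydro-1H-indene-1,5(6H)-dione, via cis-fused ketol 6 (not isolated)
Conditions: (S)-proline (0.3 equiv), DMF, rt; then H2SO4 (cat.), DMF, 95 °C
Reagents that add atoms: none
Why: Hajos–Parrish reaction (proline enamine aldol that differentiates the two ring carbonyls, then acid dehydration); (S)-proline should set C8 in the same spatial sense as in the parent methyl series.

Step 4
Reactants: 7 (R)-7a-(prop-2-yn-1-yl)-2,3,7,7a-tetrahydro-1H-indene-1,5(6H)-dione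
Product: 8 C12 ethyl dienol ether, 5-ethoxy-7a-(prop-2-yn-1-yl)-2,6,7,7a-tetrahydro-1H-inden-1-one (C12(OEt)=C11, C9=C10, C6 ketone free)
Conditions: HC(OEt)3, TsOH·H2O (cat.), EtOH/THF, rt; Et3N quench
Reagents that add atoms: triethyl orthoformate, CCOC(OCC)OCC
Why: acid-catalysed enol ether formation with an orthoester should select the enone (as its extended dienol ether) over the hindered cyclopentanone, as it does in steroidal 4-ene-3,17-diones.

Step 5
Reactants: 8 C12 ethyl dienol ether; 9 (methoxymethyl)triphenylphosphonium chloride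
Product: 11 bicyclic enone 6β-carbaldehyde (formyl cis to the propargyl group), via bis(enol ether) 10 (not isolated)
Conditions: KOC(CH3)3, THF, 0 °C → reflux; then 2 M HCl, THF, rt
Reagents that add atoms: water, O
Why: Wittig methoxymethylenation of the neopentyl C6 ketone and acid hydrolysis of both enol ethers; under the acid the aldehyde should settle as the more stable 6β-epimer, as 17-formyl hydrindanes do.

Step 6
Reactants: 11 bicyclic enone 6β-carbaldehyde
Product: 12 bicyclic enone 6β-carboxylic acid
Conditions: NaClO2, NaH2PO4, 2-methylbut-2-ene, t-BuOH/H2O, 0 °C → rt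
Reagents that add atoms: sodium chlorite, [Na+].[O-]Cl=O
Why: Pinnick oxidation is selective for the aldehyde beside the enone and the alkyne and does not epimerise C6.

Step 7
Reactants: 12 bicyclic enone 6β-carboxylic acid
Product: 13 bicyclic enone 6β-carboxylic acid 2-(trimethylsilyl)ethyl ester
Conditions: Me3SiCH2CH2OH, EDC·HCl, DMAP, CH2Cl2, rt
Reagents that add atoms: 2-(trimethylsilyl)ethanol, C[Si](C)(C)CCO
Why: Steglich-type carbodiimide esterification; the silylethyl ester lets fluoride free C7 at the end together with the silyl ethers.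

Step 8
Reactants: 13 bicyclic enone 6β-carboxylic acid 2-(trimethylsilyl)ethyl ester
Product: 15 10α-hydroxy enone ester, via ethyl dienol ether 14 (not isolated)
Conditions: HC(OEt)3, TsOH·H2O (cat.), EtOH/dioxane, rt; then pyridine, mCPBA, dioxane/H2O, 0 °C
Reagents that add atoms: 3-chloroperbenzoic acid, OOC(=O)c1cccc(Cl)c1; water, O
Why: γ-hydroxylation of an enone through its extended dienol ether, the peracid attacking the distal C9=C10 bond anti to the propargyl group; the C10 configuration does not matter because C10 later becomes a ketone.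

Step 9
Reactants: 15 10α-hydroxy enone ester
Product: 16 10α-acetoxy enone ester
Conditions: Ac2O, pyridine, DMAP (cat.), CH2Cl2, rt
Reagents that add atoms: acetic anhydride, CC(=O)OC(C)=O
Why: acetylation masks the C10 oxygen with a group that should survive the enolate, hydride and samarium steps and that mild methanolysis removes.

Step 10
Reactants: 16 10α-acetoxy enone ester
Product: 18 13α-(triethylsilyloxy) enone, via triethylsilyl dienol ether 17 (not isolated)
Conditions: LiN(i-Pr)2 (1.05 equiv), Et3SiCl, THF, −78 °C; then mCPBA, NaHCO3, CH2Cl2, −20 → 0 °C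
Reagents that add atoms: chlorotriethylsilane, CC[Si](Cl)(CC)CC; 3-chloroperbenzoic acid, OOC(=O)c1cccc(Cl)c1
Why: Rubottom oxidation, with kinetic α′-deprotonation at C13 (C11 is vinylic, and the ketone proton is far more acidic than the alkyne and acetate protons) trapped in situ, epoxidation of the silyl enol ether and silyl shift to the new oxygen; the C13 configuration is erased in step 14.

Step 11
Reactants: 18 13α-(triethylsilyloxy) enone
Product: 19 12α-alcohol (12α-hydroxy, 13α-triethylsilyloxy, 10α-acetoxy, C9=C11)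
Conditions: LiBH(s-Bu)3, THF, −78 °C; AcOH, −78 °C
Reagents that add atoms: none
Why: 1,2-reduction of the β,β-disubstituted enone by a bulky borohydride from the equatorial side should give the pseudo-axial 12α-alcohol, trans to the C8 substituent, as steroidal 4-en-3-ones give 3α-alcohols; the cold acidic quench prevents silyl migration.

Step 12
Reactants: 19 12α-alcohol
Product: 20 12α-(tert-butyldimethylsilyl) ether
Conditions: t-BuMe2SiOTf, 2,6-lutidine, CH2Cl2, −78 → 0 °C
Reagents that add atoms: tert-butyldimethylsilyl triflate, CC(C)(C)[Si](C)(C)OS(=O)(=O)C(F)(F)F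
Why: silyl triflate silylation of the hindered secondary alcohol.

Step 13
Reactants: 20 12α-(tert-butyldimethylsilyl) ether
Product: 21 13α-alcohol (12α-silyl ether kept)
Conditions: PPTS (cat.), MeOH/CH2Cl2, 0 °C → rt
Reagents that add atoms: none
Why: acid-catalysed methanolysis should remove the secondary triethylsilyl ether much faster than the tert-butyldimethylsilyl ether, and without base no 1,2-silyl migration is expected.

Step 14
Reactants: 21 13α-alcohol
Product: 22 13-ketone (12α-silyloxy ketone, C9=C11, C8 propargyl)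
Conditions: Dess–Martin periodinane, NaHCO3, CH2Cl2, 0 °C
Reagents that add atoms: none
Why: buffered Dess–Martin oxidation should leave the base-sensitive β,γ-unsaturated α-silyloxy ketone unisomerised; it is used at once.

Step 15
Reactants: 22 13-ketone
Product: 23 tricyclic alcohol (rings B, C, D): 10α-acetoxy, 12α-silyloxy, 13-hydroxy, C9=C11, C16 methylene
Conditions: SmI2, HMPA, t-BuOH, THF, −78 → 0 °C
Reagents that add atoms: none
Why: samarium diiodide ketyl–alkyne reductive cyclisation (5-exo-dig) closes ring D and gives the bridgehead C13 alcohol and the C16 methylene; the C13 configuration is dictated by the tether from C8, and α-alkoxy ketones are tolerated in ketyl cyclisations when a proton source is present.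

Step 16
Reactants: 23 tricyclic alcohol
Product: 24 tricyclic 10α,13-diol
Conditions: K2CO3, MeOH, 0 °C → rt
Reagents that add atoms: none
Why: transesterification removes the allylic acetate; the hindered silylethyl ester should survive, and the silyl group has no reason to move from the C12 oxygen to the tertiary C13 oxygen.

Step 17
Reactants: 24 tricyclic 10α,13-diol
Product: 25 tricyclic 9(11)-en-10-one
Conditions: MnO2, CH2Cl2, rt
Reagents that add atoms: none
Why: MnO2 oxidises only the allylic secondary alcohol at C10, not the tertiary C13 alcohol.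

Step 18
Reactants: 25 tricyclic 9(11)-en-10-one
Product: 26 tricyclic 10-ketone (9β-H, cis B/C fusion)
Conditions: [(Ph3P)CuH]6, H2O, benzene/THF, rt
Reagents that add atoms: none
Why: copper hydride conjugate reduction is chemoselective for the enone over the isolated methylene; C9 is set by protonation of the enolate on the β-face, away from the axial 12α-silyl ether, and later bases deprotonate C5, not C9.

Step 19
Reactants: 26 tricyclic 10-ketone; 27 ethyl (S)-2-(trifluoromethylsulfonyloxy)propanoate
Product: 28 C5-alkylated ketone (5β-H; ethyl 2-propanoate unit on the α-face of C5, C4 configuration from inversion and immaterial)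
Conditions: LiN(i-Pr)2 (2.2 equiv), THF, −78 °C; then 27, −78 → −50 °C
Reagents that add atoms: none
Why: kinetic enolate at the C5 methylene and SN2 alkylation by the α-triflyloxy ester; the electrophile should enter anti to the C6 ester, and C5 stays epimerisable toward this trans arrangement.

Step 20
Reactants: 28 C5-alkylated ketone; 29 vinylmagnesium bromide
Product: 31 10β-vinyl γ-lactone (carbonyl C3 on the C10 oxygen), via magnesium alkoxide 30 (not isolated)
Conditions: CeCl3, THF, −78 °C; then rt
Reagents that add atoms: none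
Why: organocerium 1,2-addition to the ketone from the convex β-face, anti to the C5 side chain, then lactonisation of the alkoxide onto the cis ethyl ester; only the 10α-alkoxide can close this ring.

Step 21
Reactants: 31 10β-vinyl γ-lactone
Product: 33 15-oxo lactone, via 15α-alcohol 32 (not isolated)
Conditions: SeO2 (0.5 equiv), t-BuOOH, CH2Cl2, 0 °C → rt; then Dess–Martin periodinane, NaHCO3, CH2Cl2, rt
Reagents that add atoms: tert-butyl hydroperoxide, CC(C)(C)OO
Why: selenium dioxide ene reaction and [2,3]-shift hydroxylate the only allylic methylene (C15), expected on the exo α-face, and oxidation of the crude alcohol converges on the 15-oxo-16-ene; no other ketone is present at this stage.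

Step 22
Reactants: 33 15-oxo lactone
Product: 34 15β-alcohol lactone
Conditions: NaBH4, CeCl3·7H2O, MeOH, −78 °C
Reagents that add atoms: none
Why: Luche 1,2-reduction, with hydride attacking the exo face of the bridged ketone, should give the endo 15β-alcohol.

Step 23
Reactants: 34 15β-alcohol lactone
Product: 35 13,15β-bis(triethylsilyl) ether lactone
Conditions: Et3SiOTf, 2,6-lutidine, CH2Cl2, −78 → 0 °C
Reagents that add atoms: triethylsilyl triflate, CC[Si](CC)(CC)OS(=O)(=O)C(F)(F)F
Why: the silyl triflate silylates both the secondary C15 and the tertiary bridgehead C13 hydroxyl in one operation.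

Step 24
Reactants: 35 13,15β-bis(triethylsilyl) ether lactone; 29 vinylmagnesium bromide
Product: 36 γ-hydroxy divinyl ketone (10α-hydroxy, 10β-vinyl, C3 vinyl ketone; in equilibrium with its lactol)
Conditions: THF, −78 °C; AcOH, −78 °C
Reagents that add atoms: none
Why: mono-addition of a Grignard reagent to a γ-lactone, whose magnesium lactolate is stable at −78 °C and gives the hydroxy enone on cold quench; the hindered C7 ester should not react.

Step 25
Reactants: 36 γ-hydroxy divinyl ketone
Product: 37 tetracyclic ring A enone 10α-alcohol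
Conditions: second-generation Hoveyda–Grubbs catalyst (5 mol%), toluene, 60 °C
Reagents that add atoms: none
Why: ring-closing metathesis of the C10 vinyl group with the vinyl ketone forms C1=C2 of the cyclohexenone; the 1,1-disubstituted C16 methylene is inert.

Step 26
Reactants: 37 tetracyclic ring A enone 10α-alcohol; 38 phenyl chloroformate
Product: 39 ring A enone C10 phenyl carbonate
Conditions: LiN(SiMe3)2 (1.0 equiv), THF, −78 °C; then 38, −78 → −40 °C
Reagents that add atoms: none
Why: O-acylation of the tertiary lithium alkoxide, which forms faster than the C4 enolate at −78 °C, by the small planar chloroformate.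

Step 27
Reactants: 39 ring A enone C10 phenyl carbonate
Product: 40 3-oxo 19,10-lactone
Conditions: LiN(SiMe3)2 (1.2 equiv), THF, −78 → −20 °C
Reagents that add atoms: none
Why: LiN(SiMe3)2 removes the C4 proton, the only enolisable α-position of the ketone (C2 is vinylic, C10 fully substituted), to give the cross-conjugated C3–C4 enolate, which attacks the carbonate carbonyl held on the C10 oxygen, and the tetrahedral intermediate expels phenoxide. The closest known reaction type is the Dieckmann-type intramolecular C-acylation of a ketone enolate by a carbonate or ester, which gives β-keto lactones. The γ-lactone ring (O–C10–C5–C4–C19) closes in the 5-exo-trig mode. The new quaternary stereocentre C4 is controlled by the tether: C19 can reach C4 only on the α-face that carries the C10 oxygen, so the methyl group is turned to the other face whichever C4 epimer of 39 is used. The step needs C-acylation at C4 and not reaction at C6 or at the carbonate itself; the ketone α-proton is several pKa units more acidic than the hindered C6 ester proton, only a slight excess of a hindered amide base is used, and phenoxide is too weak a nucleophile to reopen the non-enolisable β-keto lactone.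

Step 28
Reactants: 40 3-oxo 19,10-lactone
Product: 41 3β-alcohol (fully protected target gibberellin)
Conditions: (R)-2-methyl-CBS-oxazaborolidine, catecholborane, toluene, −78 → −40 °C
Reagents that add atoms: none
Why: CBS reduction with catecholborane is 1,2-selective, and with the quaternary C4 as the large group the (R)-catalyst should deliver hydride to the α-face to give the 3β (3S) alcohol; LiBH(s-Bu)3 is avoided because it would first reduce the enone in the 1,4 sense.

Step 29
Reactants: 41 3β-alcohol
Product: 42 target gibberellin, 12α,15β-dihydroxygibberellic acid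
Conditions: Bu4NF, AcOH, THF, 0 → 40 °C
Reagents that add atoms: none
Why: fluoride cleaves the three silyl ethers and, by β-elimination, the 2-(trimethylsilyl)ethyl ester, while the acetic acid buffer protects the base-sensitive allylic lactone.

Compound list
1 | cyclopentane-1,3-dione | O=C1CCC(=O)C1 | starting material
2 | 3-bromoprop-1-yne | C#CCBr | starting material
3 | 2-(prop-2-yn-1-yl)cyclopentane-1,3-dione | O=C1CCC(=O)C1CC#C | intermediate
4 | but-3-en-2-one | CC(=O)C=C | starting material
5 | 2-(3-oxobutyl)-2-(prop-2-yn-1-yl)cyclopentane-1,3-dione | CC(=O)CCC1(CC#C)C(=O)CCC1=O | intermediate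
6 | cis-fused ketol, 3a-hydroxy-7a-(prop-2-yn-1-yl)hexahydro-1H-indene-1,5-dione (C9 hydroxyl cis to propargyl) | C#CC[C@]12CCC(=O)C[C@@]1(O)CCC2=O | intermediate
7 | (R)-7a-(prop-2-yn-1-yl)-2,3,7,7a-tetrahydro-1H-indene-1,5(6H)-dione (C6 ketone, C9=C11–C12=O) | C#CC[C@]12CCC(=O)C=C1CCC2=O | intermediate
8 | C12 ethyl dienol ether, 5-ethoxy-7a-(prop-2-yn-1-yl)-2,6,7,7a-tetrahydro-1H-inden-1-one | C#CC[C@]12CCC(OCC)=CC1=CCC2=O | intermediate
9 | (methoxymethyl)triphenylphosphonium chloride | COC[P+](c1ccccc1)(c1ccccc1)c1ccccc1.[Cl-] | starting material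
10 | bis(enol ether): C12 ethyl dienol ether with C6=CH–OMe (E/Z mixture) | C#CC[C@]12CCC(OCC)=CC1=CCC2=COC | intermediate
11 | bicyclic enone 6β-carbaldehyde (formyl cis to propargyl) | C#CC[C@]12CCC(=O)C=C1CC[C@@H]2C=O | intermediate
12 | bicyclic enone 6β-carboxylic acid | C#CC[C@]12CCC(=O)C=C1CC[C@@H]2C(=O)O | intermediate
13 | bicyclic enone 6β-carboxylic acid 2-(trimethylsilyl)ethyl ester | C#CC[C@]12CCC(=O)C=C1CC[C@@H]2C(=O)OCC[Si](C)(C)C | intermediate
14 | ethyl dienol ether of 13 (C12(OEt)=C11, C9=C10) | C#CC[C@]12CCC(OCC)=CC1=CC[C@@H]2C(=O)OCC[Si](C)(C)C | intermediate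
15 | 10α-hydroxy enone ester (C10 hydroxyl trans to propargyl; epimer immaterial) | C#CC[C@]12CCC(=O)C=C1[C@@H](O)C[C@@H]2C(=O)OCC[Si](C)(C)C | intermediate
16 | 10α-acetoxy enone ester | C#CC[C@]12CCC(=O)C=C1[C@@H](OC(C)=O)C[C@@H]2C(=O)OCC[Si](C)(C)C | intermediate
17 | triethylsilyl dienol ether of 16 (C12(OSiEt3)=C13, C9=C11) | C#CC[C@]12CC=C(O[Si](CC)(CC)CC)C=C1[C@@H](OC(C)=O)C[C@@H]2C(=O)OCC[Si](C)(C)C | intermediate
18 | 13α-(triethylsilyloxy)-10α-acetoxy enone ester (C13 epimer immaterial) | C#CC[C@]12C[C@@H](O[Si](CC)(CC)CC)C(=O)C=C1[C@@H](OC(C)=O)C[C@@H]2C(=O)OCC[Si](C)(C)C | intermediate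
19 | 12α-alcohol (13α-triethylsilyloxy, 10α-acetoxy, C9=C11) | C#CC[C@]12C[C@@H](O[Si](CC)(CC)CC)[C@@H](O)C=C1[C@@H](OC(C)=O)C[C@@H]2C(=O)OCC[Si](C)(C)C | intermediate
20 | 12α-(tert-butyldimethylsilyl) ether of 19 | C#CC[C@]12C[C@@H](O[Si](CC)(CC)CC)[C@@H](O[Si](C)(C)C(C)(C)C)C=C1[C@@H](OC(C)=O)C[C@@H]2C(=O)OCC[Si](C)(C)C | intermediate
21 | 13α-alcohol (12α-silyl ether, 10α-acetate) | C#CC[C@]12C[C@@H](O)[C@@H](O[Si](C)(C)C(C)(C)C)C=C1[C@@H](OC(C)=O)C[C@@H]2C(=O)OCC[Si](C)(C)C | intermediate
22 | 13-ketone (12α-tert-butyldimethylsilyloxy, 10α-acetoxy, C9=C11, C8 propargyl) | C#CC[C@]12CC(=O)[C@@H](O[Si](C)(C)C(C)(C)C)C=C1[C@@H](OC(C)=O)C[C@@H]2C(=O)OCC[Si](C)(C)C | intermediate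
23 | tricyclic alcohol: 10α-acetoxy, 12α-silyloxy, 13-hydroxy, C9=C11, C16 methylene, C7 silylethyl ester | C=C1C[C@]23C[C@@]1(O)[C@@H](O[Si](C)(C)C(C)(C)C)C=C2[C@@H](OC(C)=O)C[C@@H]3C(=O)OCC[Si](C)(C)C | intermediate
24 | tricyclic 10α,13-diol | C=C1C[C@]23C[C@@]1(O)[C@@H](O[Si](C)(C)C(C)(C)C)C=C2[C@@H](O)C[C@@H]3C(=O)OCC[Si](C)(C)C | intermediate
25 | tricyclic 9(11)-en-10-one | C=C1C[C@]23C[C@@]1(O)[C@@H](O[Si](C)(C)C(C)(C)C)C=C2C(=O)C[C@@H]3C(=O)OCC[Si](C)(C)C | intermediate
26 | tricyclic 10-ketone (9β-H) | C=C1C[C@]23C[C@@]1(O)[C@@H](O[Si](C)(C)C(C)(C)C)C[C@H]2C(=O)C[C@@H]3C(=O)OCC[Si](C)(C)C | intermediate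
27 | ethyl (S)-2-(trifluoromethylsulfonyloxy)propanoate | C[C@H](OS(=O)(=O)C(F)(F)F)C(=O)OCC | starting material
28 | C5-alkylated ketone (5β-H, ethyl 2-propanoate unit at C5α) | C=C1C[C@]23C[C@@]1(O)[C@@H](O[Si](C)(C)C(C)(C)C)C[C@H]2C(=O)[C@@H]([C@H](C)C(=O)OCC)[C@@H]3C(=O)OCC[Si](C)(C)C | intermediate
29 | vinylmagnesium bromide | C=C[Mg]Br | starting material
30 | 10β-vinyl 10α-hydroxy ethyl ester (present as its magnesium alkoxide, drawn as the alcohol) | C=C1C[C@]23C[C@@]1(O)[C@@H](O[Si](C)(C)C(C)(C)C)C[C@H]2[C@](O)(C=C)[C@@H]([C@H](C)C(=O)OCC)[C@@H]3C(=O)OCC[Si](C)(C)C | intermediate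
31 | 10β-vinyl γ-lactone (carbonyl C3 on the C10 oxygen), 13-hydroxy, 12α-silyloxy | C=C1C[C@]23C[C@@]1(O)[C@@H](O[Si](C)(C)C(C)(C)C)C[C@H]2[C@@]4(C=C)OC(=O)[C@@H](C)[C@H]4[C@@H]3C(=O)OCC[Si](C)(C)C | intermediate
32 | 15α-alcohol of 31 | C=C1[C@H](O)[C@]23C[C@@]1(O)[C@@H](O[Si](C)(C)C(C)(C)C)C[C@H]2[C@@]4(C=C)OC(=O)[C@@H](C)[C@H]4[C@@H]3C(=O)OCC[Si](C)(C)C | intermediate
33 | 15-oxo lactone | C=C1C(=O)[C@]23C[C@@]1(O)[C@@H](O[Si](C)(C)C(C)(C)C)C[C@H]2[C@@]4(C=C)OC(=O)[C@@H](C)[C@H]4[C@@H]3C(=O)OCC[Si](C)(C)C | intermediate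
34 | 15β-alcohol lactone | C=C1[C@@H](O)[C@]23C[C@@]1(O)[C@@H](O[Si](C)(C)C(C)(C)C)C[C@H]2[C@@]4(C=C)OC(=O)[C@@H](C)[C@H]4[C@@H]3C(=O)OCC[Si](C)(C)C | intermediate
35 | 13,15β-bis(triethylsilyl) ether lactone | C=C1[C@@H](O[Si](CC)(CC)CC)[C@]23C[C@@]1(O[Si](CC)(CC)CC)[C@@H](O[Si](C)(C)C(C)(C)C)C[C@H]2[C@@]4(C=C)OC(=O)[C@@H](C)[C@H]4[C@@H]3C(=O)OCC[Si](C)(C)C | intermediate
36 | γ-hydroxy divinyl ketone (10α-hydroxy, 10β-vinyl, C3 vinyl ketone) | C=C1[C@@H](O[Si](CC)(CC)CC)[C@]23C[C@@]1(O[Si](CC)(CC)CC)[C@@H](O[Si](C)(C)C(C)(C)C)C[C@H]2[C@](O)(C=C)[C@@H]([C@H](C)C(=O)C=C)[C@@H]3C(=O)OCC[Si](C)(C)C | intermediate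
37 | tetracyclic ring A enone 10α-alcohol | C=C1[C@@H](O[Si](CC)(CC)CC)[C@]23C[C@@]1(O[Si](CC)(CC)CC)[C@@H](O[Si](C)(C)C(C)(C)C)C[C@H]2[C@]4(O)C=CC(=O)[C@@H](C)[C@H]4[C@@H]3C(=O)OCC[Si](C)(C)C | intermediate
38 | phenyl chloroformate | O=C(Cl)Oc1ccccc1 | starting material
39 | ring A enone C10 phenyl carbonate (12α-tert-butyldimethylsilyl, 13- and 15β-triethylsilyl ethers, C7 silylethyl ester) | C=C1[C@@H](O[Si](CC)(CC)CC)[C@]23C[C@@]1(O[Si](CC)(CC)CC)[C@@H](O[Si](C)(C)C(C)(C)C)C[C@H]2[C@]4(OC(=O)Oc5ccccc5)C=CC(=O)[C@@H](C)[C@H]4[C@@H]3C(=O)OCC[Si](C)(C)C | intermediate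
40 | 3-oxo 19,10-lactone | C=C1[C@@H](O[Si](CC)(CC)CC)[C@]23C[C@@]1(O[Si](CC)(CC)CC)[C@@H](O[Si](C)(C)C(C)(C)C)C[C@H]2[C@@]45C=CC(=O)[C@@](C)(C(=O)O4)[C@H]5[C@@H]3C(=O)OCC[Si](C)(C)C | intermediate
41 | 3β-alcohol (fully protected target gibberellin) | C=C1[C@@H](O[Si](CC)(CC)CC)[C@]23C[C@@]1(O[Si](CC)(CC)CC)[C@@H](O[Si](C)(C)C(C)(C)C)C[C@H]2[C@@]45C=C[C@H](O)[C@@](C)(C(=O)O4)[C@H]5[C@@H]3C(=O)OCC[Si](C)(C)C | intermediate
42 | target gibberellin, 12α,15β-dihydroxygibberellic acid (3β,12α,13,15β-tetrahydroxy-20-norgibberella-1,16-diene-7,19-dioic acid 19,10-lactone) | C=C1[C@@H](O)[C@]23C[C@@]1(O)[C@@H](O)C[C@H]2[C@@]12C=C[C@H](O)[C@@](C)(C(=O)O1)[C@H]2[C@@H]3C(=O)O | target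

Total step count: 29. Longest linear sequence: 29 steps, from 1 to 42; compounds 2, 4, 9, 27, 29 and 38 are bought.

Steps most likely to fail

Step 27. The acyl transfer may lose out to attack of the amide base on the aryl carbonate, to deprotonation at C6, or to slow removal of the hindered C4 proton. The fallback sets out from 35 and uses its lactone as the 19,10-lactone, so that its carbonyl becomes C19 and ring A is closed at C3–C4 and C1=C2 instead. LiN(i-Pr)2 followed by acrolein should give the C4 aldol adduct F1, with acrolein entering anti to C6 and therefore cis to the C10 vinyl group. Ring-closing metathesis of the two vinyl groups with the second-generation Hoveyda–Grubbs catalyst should then give the ring A allylic alcohol F2 as a C3 epimer mixture, and Dess–Martin oxidation comes back to the route at 40.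

Step 15. The samarium ketyl may lose the α-silyloxy group by reductive elimination, or be reduced to the alcohol, faster than it adds to the alkyne.

Step 28. Hydride delivery may follow the substrate bias to the β-face, anti to the C4–C19 bond, against the catalyst, so that the 3α-alcohol is formed. The fallback sets out from 40: NaBH4 with CeCl3·7H2O should give the 3α-alcohol F3; Mitsunobu inversion with PPh3, diisopropyl azodicarboxylate and formic acid should give the 3β-formate F4; KHCO3 in methanol comes back to the route at 41.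

Further compounds
F1 | step 27 | C4 aldol adduct of lactone 35 with acrolein (C4 quaternary, C3 carbinol epimers) | C=C1[C@@H](O[Si](CC)(CC)CC)[C@]23C[C@@]1(O[Si](CC)(CC)CC)[C@@H](O[Si](C)(C)C(C)(C)C)C[C@H]2[C@@]4(C=C)OC(=O)[C@](C)(C(O)C=C)[C@H]4[C@@H]3C(=O)OCC[Si](C)(C)C
F2 | step 27 | ring A allylic alcohol, 3-hydroxy-1-ene 19,10-lactone (C3 epimer mixture) | C=C1[C@@H](O[Si](CC)(CC)CC)[C@]23C[C@@]1(O[Si](CC)(CC)CC)[C@@H](O[Si](C)(C)C(C)(C)C)C[C@H]2[C@@]45C=CC(O)[C@@](C)(C(=O)O4)[C@H]5[C@@H]3C(=O)OCC[Si](C)(C)C
F3 | step 28 | 3α-alcohol (C3 epimer of 41) | C=C1[C@@H](O[Si](CC)(CC)CC)[C@]23C[C@@]1(O[Si](CC)(CC)CC)[C@@H](O[Si](C)(C)C(C)(C)C)C[C@H]2[C@@]45C=C[C@@H](O)[C@@](C)(C(=O)O4)[C@H]5[C@@H]3C(=O)OCC[Si](C)(C)C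
F4 | step 28 | 3β-formate of 41 | C=C1[C@@H](O[Si](CC)(CC)CC)[C@]23C[C@@]1(O[Si](CC)(CC)CC)[C@@H](O[Si](C)(C)C(C)(C)C)C[C@H]2[C@@]45C=C[C@H](OC=O)[C@@](C)(C(=O)O4)[C@H]5[C@@H]3C(=O)OCC[Si](C)(C)C
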